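Ring A is disconnected at C8a–C1 and C2–C3. The plan uses one feature of ring B: the C8 oxygen is vicinal to quaternary C8a and anti to the C8a methyl. Acylating C8–O with a methyl but-2-ynedioyl unit allows an intramolecular Diels–Alder reaction onto the C8a=C4a–C4=C3 diene. In one operation this builds ring A, a temporary γ-lactone (C8, O, C11, C1, C8a) and the C8a stereocentre, and it keeps C11 distinct from the C2 ester. The precursor is a ring B dienyl ester that already carries quaternary C5 and the equatorial C6 chloride. Side-chain metathesis, C4=C4a reduction, lactone reduction and kinetic C1 protonation finish the target.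

Key step: step 11

Convention: the decalin locants of the target are used for every compound. C1 bears the formyl group, C2 the ester, C4a and C8a are the ring fusion, C5 is quaternary, C6 bears chloride, C8 bears oxygen, and C11 is the formyl or lactone carbon. β is the face of the C8a methyl and α is the opposite face.
Assumption: 21 is drawn as the open hydroxy enal. Any lactol tautomer present opens under the conditions of step 15 and gives the same dienolate.

Step 1
Reactants: 1 2-methylcyclohexane-1,3-dione; 2 allyl bromide
Product: 3 2-allyl-2-methylcyclohexane-1,3-dione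
Conditions: NaOH (1.0 equiv), H2O, 23 °C
Reagents that add atoms: none
Why: C-alkylation of the stabilised 1,3-dione enolate with a reactive allylic halide is the standard entry to 2,2-disubstituted cyclohexane-1,3-diones, and the product is still achiral.

Step 2
Reactants: 3 2-allyl-2-methylcyclohexane-1,3-dione
Product: 4 (2R,3R)-2-allyl-3-hydroxy-2-methylcyclohexan-1-one (C6–OH α, cis to the allyl group; C5 methyl β)
Conditions: (S)-2-methyl-CBS-oxazaborolidine (0.2 equiv), catecholborane (1.1 equiv), toluene, −60 °C
Reagents that add atoms: none
Why: This is a Corey–Bakshi–Shibata reduction run as a desymmetrisation, in which the catalyst reads quaternary C5 as the large flank and sets C6 as R, hydride enters on the face of the small C5 methyl (anti to the allyl group) and thereby fixes C5, and catecholborane does not hydroborate the allyl group.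

Step 3
Reactants: 4 (2R,3R)-2-allyl-3-hydroxy-2-methylcyclohexan-1-one
Product: 6 (2S,3S)-2-allyl-3-chloro-2-methylcyclohexan-1-one, via triflate 5 (not isolated)
Conditions: Tf2O, 2,6-lutidine, CH2Cl2, −78 → 0 °C; then Bu4NCl, 0 → 23 °C
Reagents that add atoms: triflic anhydride, O=S(=O)(OS(=O)(=O)C(F)(F)F)C(F)(F)F (atoms in 5 only); tetrabutylammonium chloride, CCCC[N+](CCCC)(CCCC)CCCC.[Cl-]
Why: Sulfonate activation and SN2 displacement invert C6 to the β chloride, because ionisation with methyl shift would place positive charge beside the C4a carbonyl and E1cB loss is impossible with no hydrogen on C5.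

Step 4
Reactants: 6 (2S,3S)-2-allyl-3-chloro-2-methylcyclohexan-1-one
Product: 7 (2S,3S)-2-allyl-3-chloro-2,6-dimethylcyclohexan-1-one (epimers at the new C8a centre)
Conditions: LDA (1.05 equiv), THF, −78 °C; MeI, −78 → −20 °C
Reagents that add atoms: iodomethane, CI
Why: In this kinetic enolate alkylation only C8a can be deprotonated because C5 is quaternary, and the C8a configuration formed here is erased in step 5.

Step 5
Reactants: 7 (2S,3S)-2-allyl-3-chloro-2,6-dimethylcyclohexan-1-one
Product: 9 (5S,6S)-6-allyl-5-chloro-2,6-dimethylcyclohex-2-en-1-one, via silyl enol ether 8 (not isolated)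
Conditions: LDA, Me3SiCl, THF, −78 → 0 °C; then Pd(OAc)2 (1.05 equiv), MeCN, 23 °C
Reagents that add atoms: chlorotrimethylsilane, C[Si](C)(C)Cl (atoms in 8 only)
Why: Saegusa–Ito oxidation of the only possible silyl enol ether loses a β-hydride from C8 and gives the endocyclic 2-methyl enone, the more stable conjugated isomer, while the unactivated chloride and the allyl group stay untouched.

Step 6
Reactants: 9 (5S,6S)-6-allyl-5-chloro-2,6-dimethylcyclohex-2-en-1-one; 10 vinylmagnesium bromide
Product: 11 (5S,6S)-6-allyl-5-chloro-2,6-dimethyl-1-vinylcyclohex-2-en-1-ol (epimers at C4a)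
Conditions: LaCl3·2LiCl (1.0 equiv), THF, −78 → −30 °C; aq. NH4Cl at −30 °C
Reagents that add atoms: none
Why: In this 1,2-addition of a Grignard reagent to a hindered enone the lanthanum salt activates the carbonyl and damps basicity, so γ-deprotonation with chloride loss is avoided, and the C4a carbinol configuration does not matter because C4a becomes sp2.

Step 7
Reactants: 11 (5S,6S)-6-allyl-5-chloro-2,6-dimethyl-1-vinylcyclohex-2-en-1-ol
Product: 12 (4S,5S)-4-allyl-5-chloro-2,4-dimethyl-3-vinylcyclohex-2-en-1-one
Conditions: pyridinium chlorochromate (C5H5NH[CrO3Cl], 2.5 equiv), 4 Å molecular sieves, CH2Cl2, 23 °C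
Reagents that add atoms: pyridinium chlorochromate, c1cc[nH+]cc1.[O-][Cr](=O)(=O)Cl (supplies the C8 oxygen; the C4a oxygen leaves on chromium)
Why: In the Babler–Dauben oxidative transposition the chromate ester of the bis-allylic tertiary alcohol shifts [3,3] towards the more electron-rich trisubstituted ring alkene, and the C8 chromate is oxidised to the dienone in a non-basic medium that spares the β-chloro ketone.

Step 8
Reactants: 12 (4S,5S)-4-allyl-5-chloro-2,4-dimethyl-3-vinylcyclohex-2-en-1-one
Product: 13 (1S,4S,5S)-4-allyl-5-chloro-2,4-dimethyl-3-vinylcyclohex-2-en-1-ol (C8–OH α)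
Conditions: (R)-2-methyl-CBS-oxazaborolidine (0.3 equiv), catecholborane (1.5 equiv), toluene, −78 °C
Reagents that add atoms: none
Why: In this Corey–Bakshi–Shibata reduction the methyl-substituted alkene flank acts as the large group, so the (R)-catalyst delivers hydride to the β face and sets C8 as S by reagent control, while catecholborane leaves the three alkenes alone and no base touches the β-chloro ketone.

Step 9
Reactants: 14 methyl propiolate
Product: 15 4-methoxy-4-oxobut-2-ynoic acid
Conditions: LiN(SiMe3)2 (1.0 equiv), THF, −78 °C; CO2 (gas), −78 °C; aq. HCl work-up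
Reagents that add atoms: carbon dioxide, O=C=O
Why: Carboxylation of a lithium acetylide works here because the acidic propiolate C–H is removed cleanly at low temperature and the acetylide is trapped by CO2 before it can add to a second propiolate.

Step 10
Reactants: 13 (1S,4S,5S)-4-allyl-5-chloro-2,4-dimethyl-3-vinylcyclohex-2-en-1-ol; 15 4-methoxy-4-oxobut-2-ynoic acid
Product: 16 (1S,4S,5S)-4-allyl-5-chloro-2,4-dimethyl-3-vinylcyclohex-2-en-1-yl methyl but-2-ynedioate (ring B dienyl ester)
Conditions: N,N'-dicyclohexylcarbodiimide (1.3 equiv), DMAP (0.05 equiv), CH2Cl2, −20 → 0 °C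
Reagents that add atoms: none
Why: Steglich esterification under neutral cold conditions with little DMAP limits conjugate addition to the alkynoate, avoids ionising the dienylic alcohol, and retains C8 because the C8–O bond is not touched.

Step 11
Reactants: 16 ring B dienyl methyl but-2-ynedioate
Product: 17 tricyclic lactone diene (ring A 1,4-diene with C1=C2 and C4=C4a; C2–CO2Me; γ-lactone C8α–O–C11(=O)–C1; C8a methyl β; C5 methyl β and allyl α; C6 chloride β)
Conditions: PhCl (0.005 mol/L), BHT (0.1 equiv), 2,6-di-tert-butyl-4-methylpyridine (0.1 equiv), reflux (132 °C), Ar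
Reagents that add atoms: none
Why: A concerted, thermally allowed [4+2] cycloaddition places the doubly activated alkyne across the s-cis C8a=C4a–C4=C3 diene, forming C8a–C1 and C2–C3 and leaving the C1=C2 and C4=C4a alkenes. The closest known reactions are ester-tethered intramolecular Diels–Alder reactions of dienyl alkynoates and the bimolecular additions of acetylenedicarboxylates to 1-vinyl-2-methylcyclohexenes, which show that a methyl-bearing diene terminus can become a quaternary carbon. Ring A closes as the six-membered cycloaddition ring, and the five-membered lactone closes at the same moment, cis-fused to ring B, because the three-atom link C8–O–C11 ties C1 to C8a. The only new stereocentre, C8a, is controlled by C8: the short tether reaches C8a only from the α face on which C8–O stands, so the methyl group ends on the β face, anti to C8–O. The same tether fixes the regiochemistry (C1 to C8a, C2 to C3), an alkyne raises no endo/exo question, and high dilution favours ring closure over dimerisation. The β chloride at C6 is equatorial when C8–O is pseudoaxial, so the reactive half-chair, already favoured by allylic strain with the C8a methyl, has no syn-axial clash, while BHT and the hindered pyridine suppress radical and acid-triggered loss of the dienylic ester.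

Step 12
Reactants: 17 tricyclic lactone diene; 18 2-methylbut-3-en-2-ol
Product: 19 tricyclic lactone diene with the (E)-CH2CH=CHC(CH3)2OH chain on C5 (otherwise as 17)
Conditions: second-generation Hoveyda–Grubbs catalyst RuCl2(H2IMes)(=CH-C6H4-2-OiPr) (0.05 equiv), 18 (10 equiv), CH2Cl2, 40 °C
Reagents that add atoms: none
Why: Olefin cross-metathesis of an unhindered terminal alkene with an excess of a slowly dimerising tertiary allylic alcohol gives the E alkene under thermodynamic control, and the tri- and tetrasubstituted ring alkenes are inert to the catalyst.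

Step 13
Reactants: 19 tricyclic lactone diene with the full side chain
Product: 20 trans-fused lactone (as 19, with C4–C4a saturated and C4a–H α)
Conditions: Mn(dpm)3 (0.15 equiv), PhSiH3 (1.5 equiv), tBuOOH (1.5 equiv), iPrOH, 22 °C, Ar
Reagents that add atoms: none
Why: In this metal-hydride hydrogen-atom-transfer hydrogenation the manganese hydride gives a hydrogen atom to open C4 of the only electron-rich trisubstituted alkene (the 1,2-disubstituted side-chain alkene and the tetrasubstituted acceptor alkene react more slowly, and the alkyl chloride is tolerated), and the tertiary C4a radical is capped on the α face, opposite the flanking C8a and C5 methyl groups, which sets the trans ring fusion.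

Step 14
Reactants: 20 trans-fused lactone
Product: 21 methyl (4aR,5S,6S,8S,8aS)-6-chloro-1-formyl-8-hydroxy-5-[(E)-4-hydroxy-4-methylpent-2-enyl]-5,8a-dimethyl-3,4,4a,5,6,7,8,8a-octahydronaphthalene-2-carboxylate (hydroxy enal)
Conditions: iBu2AlH (2.2 equiv), CH2Cl2, −78 °C; aq. potassium sodium tartrate
Reagents that add atoms: none
Why: In this partial lactone reduction one equivalent is taken by the tertiary alcohol, the strained lactone carbonyl with its lactone-type ester geometry is more electrophilic than the hindered conjugated methyl ester, the tetrahedral aluminate survives until work-up, and the lactol should open because a five-membered bridge between C8 and an sp2 C1 strains the trans-decalin.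

Step 15
Reactants: 21 hydroxy enal
Product: 23 CNP0167913.1, via trilithium dienolate 22 (not isolated)
Conditions: LDA (3.3 equiv), THF, −78 °C; then AcOH (10 equiv) in THF, −78 °C
Reagents that add atoms: lithium diisopropylamide, CC(C)[N-]C(C)C.[Li+] (lithium in 22 only)
Why: In this deconjugative kinetic α-protonation of an extended enolate, γ-deprotonation at C3 of the hindered enal gives the C11=C1–C2=C3 dienolate, and one irreversible protonation at C1 from the α face (anti to the axial C8a methyl and relayed by the axial C8 oxygen) sets C1–H α and leaves the alkene conjugated with the ester, whereas equilibrating base is avoided because the C1 epimer would drain away as a lactol with C8–OH.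

Compound list
1 | 2-methylcyclohexane-1,3-dione | CC1C(=O)CCCC1=O | starting material
2 | allyl bromide | C=CCBr | starting material
3 | 2-allyl-2-methylcyclohexane-1,3-dione | C=CCC1(C)C(=O)CCCC1=O | intermediate
4 | (2R,3R)-2-allyl-3-hydroxy-2-methylcyclohexan-1-one | O=C1CCC[C@@H](O)[C@@]1(C)CC=C | intermediate
5 | (1R,2R)-2-allyl-2-methyl-3-oxocyclohexyl triflate (not isolated) | O=C1CCC[C@@H](OS(=O)(=O)C(F)(F)F)[C@@]1(C)CC=C | intermediate
6 | (2S,3S)-2-allyl-3-chloro-2-methylcyclohexan-1-one | O=C1CCC[C@H](Cl)[C@@]1(C)CC=C | intermediate
7 | (2S,3S)-2-allyl-3-chloro-2,6-dimethylcyclohexan-1-one, epimers at C8a | O=C1C(C)CC[C@H](Cl)[C@@]1(C)CC=C | intermediate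
8 | trimethylsilyl enol ether of 7 (not isolated) | C[Si](C)(C)OC1=C(C)CC[C@H](Cl)[C@@]1(C)CC=C | intermediate
9 | (5S,6S)-6-allyl-5-chloro-2,6-dimethylcyclohex-2-en-1-one | O=C1C(C)=CC[C@H](Cl)[C@@]1(C)CC=C | intermediate
10 | vinylmagnesium bromide | C=C[Mg]Br | starting material
11 | (5S,6S)-6-allyl-5-chloro-2,6-dimethyl-1-vinylcyclohex-2-en-1-ol, epimers at C4a | OC1(C=C)C(C)=CC[C@H](Cl)[C@@]1(C)CC=C | intermediate
12 | (4S,5S)-4-allyl-5-chloro-2,4-dimethyl-3-vinylcyclohex-2-en-1-one | O=C1C[C@H](Cl)[C@@](C)(CC=C)C(C=C)=C1C | intermediate
13 | (1S,4S,5S)-4-allyl-5-chloro-2,4-dimethyl-3-vinylcyclohex-2-en-1-ol | O[C@H]1C[C@H](Cl)[C@@](C)(CC=C)C(C=C)=C1C | intermediate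
14 | methyl propiolate | C#CC(=O)OC | starting material
15 | 4-methoxy-4-oxobut-2-ynoic acid | COC(=O)C#CC(=O)O | intermediate
16 | ring B dienyl methyl but-2-ynedioate (key-step precursor) | C=CC1=C(C)[C@@H](OC(=O)C#CC(=O)OC)C[C@H](Cl)[C@@]1(C)CC=C | intermediate
17 | tricyclic lactone diene (key-step product) | COC(=O)C1=C2C(=O)O[C@H]3C[C@H](Cl)[C@@](C)(CC=C)C(=CC1)[C@@]23C | intermediate
18 | 2-methylbut-3-en-2-ol | C=CC(C)(C)O | starting material
19 | tricyclic lactone diene with E side chain | COC(=O)C1=C2C(=O)O[C@H]3C[C@H](Cl)[C@@](C)(C/C=C/C(C)(C)O)C(=CC1)[C@@]23C | intermediate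
20 | trans-fused lactone, C4a–H α | COC(=O)C1=C2C(=O)O[C@H]3C[C@H](Cl)[C@@](C)(C/C=C/C(C)(C)O)[C@H](CC1)[C@@]23C | intermediate
21 | hydroxy enal (C1=C2, C11 aldehyde, C8–OH α) | O=CC1=C(C(=O)OC)CC[C@@H]2[C@]1(C)[C@@H](O)C[C@H](Cl)[C@@]2(C)C/C=C/C(C)(C)O | intermediate
22 | trilithium dienolate of 21 (not isolated) | [Li+].[Li+].[Li+].[O-]C=C1C(C(=O)OC)=CC[C@@H]2[C@]1(C)[C@@H]([O-])C[C@H](Cl)[C@@]2(C)C/C=C/C(C)(C)[O-] | intermediate
23 | CNP0167913.1, methyl (1R,4aR,5S,6S,8S,8aS)-6-chloro-1-formyl-8-hydroxy-5-[(E)-4-hydroxy-4-methylpent-2-enyl]-5,8a-dimethyl-1,4,4a,5,6,7,8,8a-octahydronaphthalene-2-carboxylate | COC(=O)C1=CC[C@H]2[C@](C)(C/C=C/C(C)(C)O)[C@@H](Cl)C[C@H](O)[C@]2(C)[C@H]1C=O | target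

Total step count: 15. Longest linear sequence: 14 (steps 1–8 and 10–15).

Steps most likely to fail

Step 11. Heating may ionise or eliminate the dienylic ester, or trigger a [1,5]-hydrogen shift from the C8a methyl. Either could happen faster than the tether folds into the lactone-like ester geometry that the cycloaddition needs. The fallback is a bimolecular cycloaddition followed by closure of the lactone. It sets out from dienol 13, which is heated with commercial dimethyl acetylenedicarboxylate (toluene, 110 °C), the known reaction of 1-vinyl-2-methylcyclohexenes. Of the two facial adducts only the α-face hydroxy diester F1 holds C8–OH and the C1 ester on the same side. Acid-catalysed lactonisation (camphorsulfonic acid, toluene, 80 °C) therefore converts that adduct alone into 17, where the route is rejoined.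

Step 3. Displacement at C6, next to quaternary C5, may lose to E2 elimination towards C7. The fallback replaces polar substitution by a radical one. It sets out from 4, which is acylated with methyl chlorooxoacetate (Et3N, CH2Cl2) to the methyl oxalate F2. One equivalent of CsOH (THF/H2O) then gives the caesium oxalate F3. Visible-light deoxychlorination (Ir[dF(CF3)ppy]2(dtbbpy)PF6, ethyl trichloroacetate, blue light, 60 °C) expels two CO2. The C6 radical should then take chlorine on the face opposite the allyl group, which leads back to 6.

Step 13. Hydrogen may be delivered to the wrong face of the C4a radical under the constraint of the lactone bridge. The side-chain alkene may also be reduced, or hydrogen may be abstracted from doubly allylic C3. The fallback removes the competing alkene first and uses surface hydrogenation. It sets out from 17, in which OsO4 (cat.)/NaIO4 cleaves only the unhindered terminal alkene to the aldehyde F4. H2 over palladium on carbon (EtOAc) then adds to C4=C4a from the α face, opposite both methyl groups, as known for acetylenedicarboxylate adducts of vinylcyclohexenes, and gives the trans-fused aldehyde F5. Wittig olefination with 1-(triphenylphosphoranylidene)propan-2-one gives the E enone F6. MeTi(OiPr)3, which adds to ketones but not to esters or lactones, then returns to 20.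

Further compounds
F1 | step 11 | α-face hydroxy diester adduct of 13 and dimethyl acetylenedicarboxylate | COC(=O)C1=C(C(=O)OC)[C@@]2(C)[C@@H](O)C[C@H](Cl)[C@@](C)(CC=C)C2=CC1
F2 | step 3 | (1R,2R)-2-allyl-2-methyl-3-oxocyclohexyl methyl oxalate | COC(=O)C(=O)O[C@@H]1CCCC(=O)[C@]1(C)CC=C
F3 | step 3 | caesium (1R,2R)-2-allyl-2-methyl-3-oxocyclohexyl oxalate | [Cs+].[O-]C(=O)C(=O)O[C@@H]1CCCC(=O)[C@]1(C)CC=C
F4 | step 13 | tricyclic lactone diene with C5–CH2CHO | COC(=O)C1=C2C(=O)O[C@H]3C[C@H](Cl)[C@@](C)(CC=O)C(=CC1)[C@@]23C
F5 | step 13 | trans-fused lactone with C5–CH2CHO, C4a–H α | COC(=O)C1=C2C(=O)O[C@H]3C[C@H](Cl)[C@@](C)(CC=O)[C@H](CC1)[C@@]23C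
F6 | step 13 | trans-fused lactone with C5–(E)-CH2CH=CHC(O)CH3 | COC(=O)C1=C2C(=O)O[C@H]3C[C@H](Cl)[C@@](C)(C/C=C/C(C)=O)[C@H](CC1)[C@@]23C
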